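**Plan**

1. Target numbering (1,7-dioxaspiro[4.4]nonane): ring B = O1–C2(=O)–C3(OH)–C4(OH)(CO2H)–C5; ring A = C5–C6(=O)–O7–C8(decenyl)–C9H2.
2. Retrosynthesis: free the acid from its tert-butyl ester; take C3–OH back to C3=O and then C3H2; cut the C4–C5 bond, which opens ring B to a 2-oxosuccinate (oxaloacetate) ester of the ring A α-hydroxy lactone; then cut O1–C2 (ester), C5–O1 (enolate oxidation), ring A (malonate + (R)-epoxide) and the epoxide ((R)-epichlorohydrin + C9 Grignard reagent).
3. Forward: the chain is joined first, ring A is built, O1 is placed on C5, the oxaloacetyl arm is hung on O1, ring B is closed by the C4–C5 bond, then C3 is adjusted and the acid freed.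
4. Feature used: in the arm-bearing lactone the C5–H of ring A is tertiary and captodative (between lactone C6=O and acyloxy O1) and lies δ to the arm ketone (future C4). A 1,6-hydrogen shift to the excited ketone gives a 1,5-biradical that closes five-membered ring B. This is the bond that alkylcitrate biosynthesis makes between the oxaloacetate carbonyl and the α-carbon of the fatty acid unit.
5. Stereochemistry: C8 from (R)-epichlorohydrin; O1 on C5 trans to the chain by 1,3-induction in the enolate oxidation; C5 (retention) and C4 (hydrogen-bonded biradical) in the photocyclisation; C3 by hydroxyl-directed hydride delivery.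

Key step: step 7

Remark: atom labels in the Why lines follow the target numbering; 16 is a keto–enol mixture and is drawn as the keto tautomer, the form that absorbs at 365 nm.

**Route**

Step 1
Reactants: 1 (R)-epichlorohydrin; 2 9-bromonon-1-ene
Product: 5 (2R)-2-(dec-9-en-1-yl)oxirane, via Grignard reagent 3 (not isolated), via chlorohydrin 4 (not isolated)
Conditions: 2, Mg, THF; then 1, CuI (10 mol %), −40 to 0 °C; then NaOH (aq), rt
Reagents that add atoms: none
Why: Copper-catalysed Grignard opening of the epoxide at its CH2 terminus (the C–Cl bond is kept) followed by Williamson closure of the chlorohydrin; the stereocentre of 1 is not touched, so 5 is (R) and becomes C8.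

Step 2
Reactants: 5 (2R)-2-(dec-9-en-1-yl)oxirane; 6 diethyl malonate
Product: 7 ethyl (5R)-5-(dec-9-en-1-yl)-2-oxooxolane-3-carboxylate (C3 epimers)
Conditions: NaOEt (1.1 equiv), EtOH, 78 °C; then AcOH
Reagents that add atoms: none
Why: Malonic ester γ-lactone synthesis: the malonate anion opens the terminal epoxide at CH2 (SN2) and the alkoxide lactonises onto one ester, which forms ring A without touching C8.

Step 3
Reactants: 7 ethyl (5R)-5-(dec-9-en-1-yl)-2-oxooxolane-3-carboxylate
Product: 8 (5R)-5-(dec-9-en-1-yl)oxolan-2-one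
Conditions: LiCl, H2O (2 equiv), DMSO, 150 °C
Reagents that add atoms: none
Why: Krapcho dealkoxycarbonylation of the malonate-type lactone ester; lactone, alkene and C8 are unaffected.

Step 4
Reactants: 8 (5R)-5-(dec-9-en-1-yl)oxolan-2-one
Product: 9 (3R,5R)-5-(dec-9-en-1-yl)-3-hydroxyoxolan-2-one
Conditions: NaN(SiMe3)2, THF, −78 °C; then the oxaziridine, −78 °C; then AcOH
Reagents that add atoms: trans-3-phenyl-2-(phenylsulfonyl)oxaziridine (racemic), O=S(=O)(c1ccccc1)N1OC1c1ccccc1
Why: Davis oxidation of the sodium lactone enolate; the oxaziridine should approach the enolate face anti to the chain on C8 (1,3-induction across the five-membered ring), so O1 is set trans to the chain and the minor cis epimer is removed by chromatography.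

Step 5
Reactants: 10 Meldrum's acid; 11 oxalyl chloride; 12 tert-butanol
Product: 14 tert-butyl 2-(2,2-dimethyl-4,6-dioxo-1,3-dioxan-5-ylidene)-2-hydroxyacetate, via tert-butyl chlorooxoacetate 13 (not isolated)
Conditions: 12, 11 (3 equiv), Et2O, 0 °C, then evaporation; then 10, pyridine (2 equiv), CH2Cl2, 0 °C to rt
Reagents that add atoms: none
Why: Alcoholysis of one acid chloride group of oxalyl chloride, then C-acylation of Meldrum's acid (Oikawa–Yonemitsu acyl Meldrum's acid synthesis).

Step 6
Reactants: 9 (3R,5R)-5-(dec-9-en-1-yl)-3-hydroxyoxolan-2-one; 14 tert-butyl 2-(2,2-dimethyl-4,6-dioxo-1,3-dioxan-5-ylidene)-2-hydroxyacetate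
Product: 16 1-tert-butyl 4-[(3R,5R)-5-(dec-9-en-1-yl)-2-oxooxolan-3-yl] 2-oxobutanedioate, via acylketene 15 (not isolated)
Conditions: PhMe, 85 °C
Reagents that add atoms: none
Why: Oikawa–Yonemitsu alcoholysis: thermal loss of acetone and CO2 from 14 gives acylketene 15, which the secondary alcohol traps as the 3-oxo ester; the neutral conditions should leave the C5–H stereocentre and the tert-butyl ester intact.

Step 7
Reactants: 16 1-tert-butyl 4-[(3R,5R)-5-(dec-9-en-1-yl)-2-oxooxolan-3-yl] 2-oxobutanedioate
Product: 18 tert-butyl (4R,5S,8R)-8-(dec-9-en-1-yl)-4-hydroxy-2,6-dioxo-1,7-dioxaspiro[4.4]nonane-4-carboxylate, via 1,5-biradical 17 (not isolated)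
Conditions: hν (365 nm), degassed benzene (5 mM), rt
Reagents that add atoms: none
Why: Proposed new method: n→π* excitation of the arm ketone (future C4; a 2-oxo ester absorbing near 350 nm, where lactones and alkene are transparent) should give a triplet whose oxygen abstracts the C5–H of ring A through a seven-membered transition state (1,6-hydrogen shift), and the resulting 1,5-biradical 17 combines to the C4–C5 bond. The closest known reaction type is the Norrish–Yang photocyclisation of 3-oxo esters by δ-hydrogen abstraction from the ester alkyl group to 3-hydroxy-4-butanolides, which has not been shown for a 2-oxosuccinate ester or for a lactone C–H that becomes a spiro centre. Ring B is closed in the five-membered mode by radical–radical combination of the two biradical termini, both fully substituted, while ring A is already present and becomes spiro-fused. C5 should form with retention, because the ketyl carbon is held on the lactone face from which the hydrogen left (the face cis to the chain on C8) and combines before the tether can rotate through the lactone plane, and C4 should place its OH cis to the ring A carbonyl C6=O because the ketyl O–H is hydrogen-bonded to that carbonyl in the biradical (non-polar solvent). The step needs site selectivity for C5–H, secured because this is the only tertiary captodative C–H (between C6=O and the acyloxy O1) and the only activated C–H within reach, because the tert-butyl ester has no γ-hydrogen for Norrish type 2 cleavage, and because the radical pathway ignores the acidic C3H2 that would be deprotonated first in any base-mediated aldol. The product has no chromophore at the irradiation wavelength and should not react further.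

Step 8
Reactants: 18 tert-butyl (4R,5S,8R)-8-(dec-9-en-1-yl)-4-hydroxy-2,6-dioxo-1,7-dioxaspiro[4.4]nonane-4-carboxylate
Product: 19 tert-butyl (4R,5S,8R)-8-(dec-9-en-1-yl)-3,4-dihydroxy-2,6-dioxo-1,7-dioxaspiro[4.4]nonane-4-carboxylate (both C3 epimers)
Conditions: LDA (2.5 equiv), THF, −78 °C; then the oxaziridine, −78 °C; then AcOH
Reagents that add atoms: trans-3-phenyl-2-(phenylsulfonyl)oxaziridine (racemic), O=S(=O)(c1ccccc1)N1OC1c1ccccc1
Why: Davis oxidation of the alkoxide–enolate dianion (Fráter–Seebach-type dianion, whose β-oxido group does not eliminate); C3 is the only enolisable carbon (C4 and C5 are quaternary) and its configuration is deliberately left open because step 9 erases it.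

Step 9
Reactants: 19 tert-butyl (4R,5S,8R)-8-(dec-9-en-1-yl)-3,4-dihydroxy-2,6-dioxo-1,7-dioxaspiro[4.4]nonane-4-carboxylate
Product: 20 tert-butyl (4S,5S,8R)-8-(dec-9-en-1-yl)-4-hydroxy-2,3,6-trioxo-1,7-dioxaspiro[4.4]nonane-4-carboxylate
Conditions: IBX, EtOAc, 75 °C
Reagents that add atoms: none
Why: IBX oxidation of the secondary α-hydroxy lactone to the 2,3-dioxo lactone; IBX does not cleave the 3,4-diol, the tertiary C4–OH is inert, and the new ketone has no α-hydrogen to enolise (the 4S descriptor is a priority change only).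

Step 10
Reactants: 20 tert-butyl (4S,5S,8R)-8-(dec-9-en-1-yl)-4-hydroxy-2,3,6-trioxo-1,7-dioxaspiro[4.4]nonane-4-carboxylate
Product: 21 tert-butyl (3R,4R,5S,8R)-8-(dec-9-en-1-yl)-3,4-dihydroxy-2,6-dioxo-1,7-dioxaspiro[4.4]nonane-4-carboxylate
Conditions: NaBH(OAc)3, MeCN/AcOH, −20 °C
Reagents that add atoms: none
Why: Hydroxyl-directed triacetoxyborohydride reduction (Saksena–Evans type): the C4–OH binds boron and delivers hydride to the C3 ketone on its own face, which is also the face away from the tert-butyl ester, so C3–OH should end trans to C4–OH (3R); lactones and esters are not reduced by this reagent.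

Step 11
Reactants: 21 tert-butyl (3R,4R,5S,8R)-8-(dec-9-en-1-yl)-3,4-dihydroxy-2,6-dioxo-1,7-dioxaspiro[4.4]nonane-4-carboxylate
Product: 22 (3R,4R,5S,8R)-8-(dec-9-en-1-yl)-3,4-dihydroxy-2,6-dioxo-1,7-dioxaspiro[4.4]nonane-4-carboxylic acid
Conditions: TFA/CH2Cl2 (1:4), 0 °C to rt
Reagents that add atoms: none
Why: Acidolysis of the tert-butyl ester (E1 loss of isobutene); the two γ-lactones, the alcohols and the monosubstituted alkene should tolerate short exposure to cold TFA, and no stereocentre is touched.

**Compound list**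

1 | (R)-epichlorohydrin, (2R)-2-(chloromethyl)oxirane | ClC[C@H]1CO1 | starting material
2 | 9-bromonon-1-ene | C=CCCCCCCCBr | starting material
3 | non-8-en-1-ylmagnesium bromide | C=CCCCCCCC[Mg]Br | intermediate
4 | (2R)-1-chlorododec-11-en-2-ol (present as its bromomagnesium alkoxide) | ClC[C@H](O)CCCCCCCCC=C | intermediate
5 | (2R)-2-(dec-9-en-1-yl)oxirane | C=CCCCCCCCC[C@@H]1CO1 | intermediate
6 | diethyl malonate | CCOC(=O)CC(=O)OCC | starting material
7 | ethyl (5R)-5-(dec-9-en-1-yl)-2-oxooxolane-3-carboxylate (C3 epimers) | C=CCCCCCCCC[C@@H]1CC(C(=O)OCC)C(=O)O1 | intermediate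
8 | (5R)-5-(dec-9-en-1-yl)oxolan-2-one | C=CCCCCCCCC[C@@H]1CCC(=O)O1 | intermediate
9 | (3R,5R)-5-(dec-9-en-1-yl)-3-hydroxyoxolan-2-one | C=CCCCCCCCC[C@@H]1C[C@@H](O)C(=O)O1 | intermediate
10 | Meldrum's acid, 2,2-dimethyl-1,3-dioxane-4,6-dione | CC1(C)OC(=O)CC(=O)O1 | starting material
11 | oxalyl chloride | O=C(Cl)C(=O)Cl | starting material
12 | tert-butanol | CC(C)(C)O | starting material
13 | tert-butyl chlorooxoacetate | CC(C)(C)OC(=O)C(=O)Cl | intermediate
14 | tert-butyl 2-(2,2-dimethyl-4,6-dioxo-1,3-dioxan-5-ylidene)-2-hydroxyacetate | CC(C)(C)OC(=O)C(O)=C1C(=O)OC(C)(C)OC1=O | intermediate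
15 | tert-butyl 2,4-dioxobut-3-enoate (acylketene) | CC(C)(C)OC(=O)C(=O)C=C=O | intermediate
16 | 1-tert-butyl 4-[(3R,5R)-5-(dec-9-en-1-yl)-2-oxooxolan-3-yl] 2-oxobutanedioate | C=CCCCCCCCC[C@@H]1C[C@@H](OC(=O)CC(=O)C(=O)OC(C)(C)C)C(=O)O1 | intermediate
17 | 1,5-biradical from 16 (radical centres at future C4 and C5) | C=CCCCCCCCC[C@@H]1C[C](OC(=O)C[C](O)C(=O)OC(C)(C)C)C(=O)O1 | intermediate
18 | tert-butyl (4R,5S,8R)-8-(dec-9-en-1-yl)-4-hydroxy-2,6-dioxo-1,7-dioxaspiro[4.4]nonane-4-carboxylate | C=CCCCCCCCC[C@@H]1C[C@@]2(OC(=O)C[C@]2(O)C(=O)OC(C)(C)C)C(=O)O1 | intermediate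
19 | tert-butyl (4R,5S,8R)-8-(dec-9-en-1-yl)-3,4-dihydroxy-2,6-dioxo-1,7-dioxaspiro[4.4]nonane-4-carboxylate (both C3 epimers) | C=CCCCCCCCC[C@@H]1C[C@@]2(OC(=O)C(O)[C@]2(O)C(=O)OC(C)(C)C)C(=O)O1 | intermediate
20 | tert-butyl (4S,5S,8R)-8-(dec-9-en-1-yl)-4-hydroxy-2,3,6-trioxo-1,7-dioxaspiro[4.4]nonane-4-carboxylate | C=CCCCCCCCC[C@@H]1C[C@@]2(OC(=O)C(=O)[C@]2(O)C(=O)OC(C)(C)C)C(=O)O1 | intermediate
21 | tert-butyl (3R,4R,5S,8R)-8-(dec-9-en-1-yl)-3,4-dihydroxy-2,6-dioxo-1,7-dioxaspiro[4.4]nonane-4-carboxylate | C=CCCCCCCCC[C@@H]1C[C@@]2(OC(=O)[C@H](O)[C@]2(O)C(=O)OC(C)(C)C)C(=O)O1 | intermediate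
22 | (3R,4R,5S,8R)-8-(dec-9-en-1-yl)-3,4-dihydroxy-2,6-dioxo-1,7-dioxaspiro[4.4]nonane-4-carboxylic acid | C=CCCCCCCCC[C@@H]1C[C@@]2(OC(=O)[C@H](O)[C@]2(O)C(=O)O)C(=O)O1 | target

**Count and risks**

Total step count: 11. Longest linear sequence: 10 (steps 1–4 and 6–11; step 5 is a one-step branch).

Steps most likely to fail:

1. Step 7 (proposed new method).
 - What may go wrong: reverse hydrogen transfer within the biradical may outrun C–C bond formation between two fully substituted radical centres, which returns 16 and scrambles C5. The tether may rotate to the other lactone face before closure, giving the C5 epimer. Slow keto–enol exchange may starve the absorbing tautomer.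
 - Fallback (known chemistry; the C4–C5 bond is made between two molecules by a tartrate enolate aldol and both rings are closed afterwards by lactonisation): it sets out from epoxide 5 and comes back at target 22.
 - 2-Lithio-1,3-dithiane opens 5 at CH2 and the alkoxide is trapped with TBSOTf in the same flask to give 2-[(2R)-2-[(tert-butyldimethylsilyl)oxy]dodec-11-en-1-yl]-1,3-dithiane F1.
 - n-BuLi and then ethyl chloroformate give ethyl 2-[(2R)-2-[(tert-butyldimethylsilyl)oxy]dodec-11-en-1-yl]-1,3-dithiane-2-carboxylate F2.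
 - MeI and CaCO3 in aqueous MeCN release ethyl (4R)-4-[(tert-butyldimethylsilyl)oxy]-2-oxotetradec-13-enoate F3.
 - The lithium enolate of commercial dimethyl (4R,5R)-2,2-dimethyl-1,3-dioxolane-4,5-dicarboxylate (LDA, THF, −78 °C) should react on the face away from its neighbouring ester group and add to the ketone of F3, giving dimethyl (4R,5R)-4-[(2S,4R)-4-[(tert-butyldimethylsilyl)oxy]-1-ethoxy-2-hydroxy-1-oxotetradec-13-en-2-yl]-2,2-dimethyl-1,3-dioxolane-4,5-dicarboxylate F4.
 - Aqueous TFA (silyl ether and acetonide off, ring A closes), then LiOH and acidification (methyl esters off, ring B closes) should give 22.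

2. Step 8.
 - What may go wrong: retro-aldol fragmentation of the lithium alkoxide of the tertiary β-hydroxy lactone, which breaks the bond made in step 7, may compete with enolate oxidation.
 - Fallback (no strong base; C3 is raised to the ketone level by condensation and oxidative cleavage): it sets out from 18 and comes back at 20, replacing steps 8 and 9.
 - tert-Butoxybis(dimethylamino)methane (PhMe, 80 °C) condenses at the C3 methylene to give tert-butyl (4R,5S,8R)-8-(dec-9-en-1-yl)-3-[(dimethylamino)methylidene]-4-hydroxy-2,6-dioxo-1,7-dioxaspiro[4.4]nonane-4-carboxylate F5 (enamine geometry immaterial).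
 - Singlet oxygen (O2, tetraphenylporphyrin, visible light, CH2Cl2, −78 °C) cleaves the enamine C=C bond to ketone 20; the monosubstituted alkene is inert to singlet oxygen.

3. Step 4.
 - What may go wrong: facial discrimination by the remote C8 substituent may be insufficient in the enolate oxidation, so that much cis epimer forms.
 - Fallback (the C5–O1 configuration is set by SN2 inversion): it sets out from 8 and comes back at 9.
 - The cis alcohol (3S,5R)-5-(dec-9-en-1-yl)-3-hydroxyoxolan-2-one F6, formed from 8 under the step 4 conditions and separated, is inverted under Mitsunobu conditions (4-nitrobenzoic acid, PPh3, DIAD, THF) to (3R,5R)-5-(dec-9-en-1-yl)-2-oxooxolan-3-yl 4-nitrobenzoate F7.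
 - Mild methanolysis (K2CO3, MeOH, 0 °C, acidic work-up) returns 9.

**Further compounds**

F1 | step 7 | 2-[(2R)-2-[(tert-butyldimethylsilyl)oxy]dodec-11-en-1-yl]-1,3-dithiane | C=CCCCCCCCC[C@@H](O[Si](C)(C)C(C)(C)C)CC1SCCCS1
F2 | step 7 | ethyl 2-[(2R)-2-[(tert-butyldimethylsilyl)oxy]dodec-11-en-1-yl]-1,3-dithiane-2-carboxylate | C=CCCCCCCCC[C@@H](O[Si](C)(C)C(C)(C)C)CC1(C(=O)OCC)SCCCS1
F3 | step 7 | ethyl (4R)-4-[(tert-butyldimethylsilyl)oxy]-2-oxotetradec-13-enoate | C=CCCCCCCCC[C@@H](O[Si](C)(C)C(C)(C)C)CC(=O)C(=O)OCC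
F4 | step 7 | dimethyl (4R,5R)-4-[(2S,4R)-4-[(tert-butyldimethylsilyl)oxy]-1-ethoxy-2-hydroxy-1-oxotetradec-13-en-2-yl]-2,2-dimethyl-1,3-dioxolane-4,5-dicarboxylate | C=CCCCCCCCC[C@@H](O[Si](C)(C)C(C)(C)C)C[C@@](O)(C(=O)OCC)[C@]1(C(=O)OC)OC(C)(C)O[C@H]1C(=O)OC
F5 | step 8 | tert-butyl (4R,5S,8R)-8-(dec-9-en-1-yl)-3-[(dimethylamino)methylidene]-4-hydroxy-2,6-dioxo-1,7-dioxaspiro[4.4]nonane-4-carboxylate | C=CCCCCCCCC[C@@H]1C[C@@]2(OC(=O)C(=CN(C)C)[C@]2(O)C(=O)OC(C)(C)C)C(=O)O1
F6 | step 4 | (3S,5R)-5-(dec-9-en-1-yl)-3-hydroxyoxolan-2-one | C=CCCCCCCCC[C@@H]1C[C@H](O)C(=O)O1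
F7 | step 4 | (3R,5R)-5-(dec-9-en-1-yl)-2-oxooxolan-3-yl 4-nitrobenzoate | C=CCCCCCCCC[C@@H]1C[C@@H](OC(=O)c2ccc(cc2)[N+](=O)[O-])C(=O)O1
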